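## The problem

- Target 27 is a labdane: a trans-fused decalin (ring A = C1–C5, C10; ring B = C5–C10) with an axial C20 methyl on C10, a quaternary C4 carrying the equatorial C18 methyl and the axial C19 acid, an exocyclic C8=C17 methylene, and a chain on C9 that ends in the C15 stearate.
- The four contiguous ring stereocentres can be relayed from one another. C5 can fix the ring fusion at C10, the axial C20 methyl then screens the β face for alkylation at C4, and C9 beside a C8 carbonyl settles as the equatorial epimer.
- C13 lies four bonds from the ring and cannot be controlled from it. It must arrive in a chiral-pool fragment, so one chain bond near C11–C12 has to be made in a coupling.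
- The C8=C17 alkene migrates into the ring under acid and excludes hydrogenation once it is present. The stearate does not survive hydrides, amide bases or thiolates. The C19 ester is neopentyl and axial and cannot be saponified, so its release must be planned.
- The enabling feature is C10, a methyl-bearing quaternary carbon flanked by C5 and C9. If ring A carries an exocyclic methylene at C10, hydrogen-atom transfer turns that methylene into C20 and leaves a tertiary radical. This radical can bond to C9 of an electron-poor C9=C11 alkene hung from C5, which closes ring B. A C8 carbonyl in the tether then supplies C17, and the group on C11 opens the way to the chain.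

## Retrosynthesis

**27 ⇒ 25 + 26 (C15–O acyl bond).** The stearate is the most fragile group toward every base and nucleophile used earlier, so it is put on last. Hydroxy acid 25 is smaller by eighteen carbons. The forward step must acylate a primary alcohol beside a free neopentyl acid; any mixed anhydride hydrolyses at its unhindered carbonyl on work-up.

**25 ⇒ 24 ⇒ 23 ⇒ 21 (protecting groups, then C4–C18).** Carrying a quaternary C4 from the start would require a methyl/ester stereocentre to be set without a rigid framework. In trans-decalin 21 the axial C20 methyl blocks the β face, so the ester enolate should be methylated from the α face and the ester becomes axial C19. The forward steps must enolise a hindered ester fully, then free the acid by SN2 demethylation of 23 (saponification is not an option) and remove the silyl ether of 24 without acid.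

**21 ⇒ 20 (C8=C17).** The alkene comes from the C8 ketone by Wittig methylenation, placed after all conjugate chemistry and before the amide-base step, where a ketone would interfere. C9 is epimerisable in 20, but the wanted epimer is the stable one.

**20 ⇒ 12 + 17 (C11–C12).** The chain is joined by copper-catalysed conjugate addition of Grignard reagent 18, made from bromide 17, to exo-methylene ketone 12.
- The neighbouring cut, alkylation of an α-sulfonyl carbanion at C11, would need strong base in a molecule whose C4 ester proton is about as acidic, and on a β-sulfonyl ketone that expels sulfinate readily.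
- That tendency is used instead: 12 arises from 11 by E1cB loss of sulfinate. Both C9 epimers of 11 converge, and C9 is reset by protonation after the addition.
- Bromide 17 brings C13 from half ester 13, whose acid and ester ends are already different: the acid end becomes C12 (via 14 and 15) and the ester end becomes C15 (via 16).

**11 ⇒ 10 (C9–C10, ring B; key step).** Hydrogen-atom transfer to the C10 methylene of 10 gives the C20 methyl and a tertiary radical that closes ring B on C9.
- Against a polar closure (aldol or Michael onto a C10 ketone), the radical route makes the quaternary centre without an enolate at a ring-fusion carbon and tolerates the ester.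
- The precursor 10 is monocyclic with two stereocentres.
- The forward reaction must attack C9 rather than C11 and give the trans fusion.

**10 ⇒ 9 ⇒ 8 ⇒ 7 (C11–S, then C8–C9).** The sulfone is introduced by conjugate addition of benzenesulfinate to ynone 9, itself from aldehyde 7 by acetylide addition (8) and oxidation. A cross-metathesis of a C8 allylic alcohol with a vinyl sulfone looks shorter, but that diene would ring-close between C9 and the C10 methylene to an octalin before it cross-couples.

**7 ⇒ 6 ⇒ 4 ⇒ 3 (C8–O, then C10=C20).** The allyl group of 4 is taken to the aldehyde by hydroboration–oxidation and alcohol oxidation; the methylene comes from ketone 3 by Wittig reaction. The forward hydroboration must select the monosubstituted alkene over the 1,1-disubstituted one.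

**3 ⇒ 1 (C5–C6 and the C4 hydrogen).** Asymmetric copper hydride reduction of enone ester 1 delivers hydride to the ester-bearing carbon and a regiodefined enolate at C5, which is allylated trans to the ester. One catalytic step sets C4, which relays to C5 and from there to C10. C4 is later flattened and reset under control of C10.

## Roads not taken

**Alternative 1:** The cut goes through C5–C10 and C8–C9 at once and opens both rings to trienal A2. In A2 an E-enal (C9=C10, methyl on C10) is tethered through C1–C4 to an E,E-silyloxydiene (C5=C6–C7=C8). Heating or Me2AlCl would give trans-fused octalin A1 with C5, C10, C9 and C8 set together.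
- Merits: two rings, two C–C bonds and the C10 quaternary centre in one step, with C4 already quaternary. In bonds made per step this is better than the chosen plan, which buys ring A and closes only ring B.
- Weak points: the dienophile carbon C10 is fully substituted and the diene end C5 is neopentyl, so the cycloaddition is slow and a Lewis acid endangers the silyl dienol ether. Facial control must come from the open-chain C4 centre, whose methyl and ester differ little in size, and that centre itself must be made enantioselectively. A1 also carries a C6=C7 alkene and a C8 silyl ether that must be removed or converted, and its C9 aldehyde still needs five carbons and C13.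
- Comparison: against its convergence, the chosen plan sets stereochemistry relayed through ring-held intermediates from one catalytic step, and a key product (11) in which every functional group is used.

**Alternative 2:** The cuts are C10–C20 and C5–C6 on the same enone ester 1, read with the ester carbon as C9 and the ketone as C4. Me2Zn with Cu(OTf)2 and a chiral N-heterocyclic carbene would add methyl to the ester-bearing carbon, and allylation of the zinc enolate would give A3.
- Merits: the C10 quaternary centre is set in the first step by a catalytic asymmetric addition whose selectivity is easier to predict than the diastereoselectivity of a radical ring closure. In this respect the road is better.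
- Weak points: no ring closes. Ring B must be built afterwards from the allyl group and the C9 ester. The C4 ketone of A3 must be turned into a quaternary carbon with methyl and an axial carboxyl, which is much harder than methylating an existing ester. C8, C17 and the chain each need separate steps.
- Comparison: the chosen plan sets against it a key step that closes ring B, creates C10 and leaves the C8 carbonyl and a C11 leaving group in place, with C19 present from the first compound.

**Alternative 3:** The cut is C3–C4, with ring A seen as the contraction product of a seven-membered homologue. In epoxide A5 the seven-membered ring contains C19. BF3·OEt2 would open the C4–C19 epoxide at tertiary C4 while C3 shifts from C19 to C4, giving trans-decalin aldehyde A4 with the C18 methyl, an axial C19 aldehyde and a C9 ketal.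
- Merits: C4 is set stereospecifically by a 1,2-shift with inversion, in principle more certain than a face-selective methylation, and the aldehyde is oxidised to the acid without any hindered-ester cleavage. Here the road is as good as or better than the chosen one.
- Weak points: A5 needs a bicyclo[5.4.0]undecene with the angular methyl, a trans fusion and a face-selective epoxidation on a ring size with poor conformational control. Hydride shift from C19 competes with the alkyl shift. The step builds no bond of rings A/B beyond the contraction and leaves C8, C9 and the chain untouched.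
- Comparison: the chosen plan sets against it a six-membered starting ring from the catalogue, the established α-face methylation of C4 ester enolates under an axial C10 methyl, and a key step that does skeletal work.

Key step: step 8

Remark: the facial sense of the copper hydride catalyst on an ester-substituted enone is assigned by analogy with 3-alkylcyclohexenones; if it proves opposite, the mirror-image ligand is used and nothing else changes.

## Route

Step 1
Reactants: 1 methyl 3-oxocyclohex-1-ene-1-carboxylate
Product: 3 methyl (1R,2S)-3-oxo-2-(prop-2-en-1-yl)cyclohexane-1-carboxylate, via bis-enol diphenylsilyl ether 2 (not isolated)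
Conditions: CuCl (5 mol %), NaOt-Bu (5 mol %), (R)-p-tol-BINAP (5 mol %), Ph2SiH2 (0.55 equiv), toluene, 0 °C; then Bu4N[Ph3SiF2], allyl bromide, CH2Cl2, rt
Reagents that add atoms: allyl bromide, C=CCBr
Why: Asymmetric copper hydride conjugate reduction with enolate trapping; hydride enters at the ester-bearing carbon (β to the ketone) on the face chosen by the ligand, setting C4 (1R), and fluoride releases the regiodefined enolate, which is allylated at C5 anti to the neighbouring ester (2S), also the more stable trans arrangement.

Step 2
Reactants: 3 methyl (1R,2S)-3-oxo-2-(prop-2-en-1-yl)cyclohexane-1-carboxylate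
Product: 4 methyl (1R,2S)-3-methylidene-2-(prop-2-en-1-yl)cyclohexane-1-carboxylate
Conditions: Ph3PCH3Br, KOt-Bu, THF, 0 °C to rt
Reagents that add atoms: methyltriphenylphosphonium bromide, C[P+](c1ccccc1)(c1ccccc1)c1ccccc1.[Br-]
Why: Wittig methylenation of an unhindered cyclohexanone; the ester is not attacked by the ylide and any epimerisation at C5 only returns the trans isomer.

Step 3
Reactants: 4 methyl (1R,2S)-3-methylidene-2-(prop-2-en-1-yl)cyclohexane-1-carboxylate
Product: 6 methyl (1R,2S)-2-(3-hydroxypropyl)-3-methylidenecyclohexane-1-carboxylate, via alkyl(disiamyl)borane 5 (not isolated)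
Conditions: (Sia)2BH (from BH3·THF and 2-methylbut-2-ene), THF, 0 °C; then NaBO3·4H2O, H2O, rt
Reagents that add atoms: sodium perborate, [Na+].[O-]OB=O
Why: Hydroboration–oxidation; disiamylborane adds to monosubstituted terminal alkenes much faster than to 1,1-disubstituted ones and the C10 methylene is further screened by the branched C5, while perborate oxidises the borane without saponifying the ester.

Step 4
Reactants: 6 methyl (1R,2S)-2-(3-hydroxypropyl)-3-methylidenecyclohexane-1-carboxylate
Product: 7 methyl (1R,2S)-3-methylidene-2-(3-oxopropyl)cyclohexane-1-carboxylate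
Conditions: Dess–Martin periodinane, NaHCO3, CH2Cl2, 0 °C to rt
Reagents that add atoms: none
Why: Dess–Martin oxidation of a primary alcohol to the aldehyde under buffered conditions that leave the exocyclic alkene and the ester alone.

Step 5
Reactants: 7 methyl (1R,2S)-3-methylidene-2-(3-oxopropyl)cyclohexane-1-carboxylate
Product: 8 methyl (1R,2S)-2-(3-hydroxypent-4-yn-1-yl)-3-methylidenecyclohexane-1-carboxylate (both carbinol epimers)
Conditions: HC≡CMgBr, THF, −78 to 0 °C; aq NH4Cl
Reagents that add atoms: ethynylmagnesium bromide, C#C[Mg]Br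
Why: Grignard addition to an aldehyde, which reacts far faster than the secondary methyl ester at low temperature; the new carbinol centre is not controlled because step 6 removes it.

Step 6
Reactants: 8 methyl (1R,2S)-2-(3-hydroxypent-4-yn-1-yl)-3-methylidenecyclohexane-1-carboxylate
Product: 9 methyl (1R,2S)-3-methylidene-2-(3-oxopent-4-yn-1-yl)cyclohexane-1-carboxylate
Conditions: Dess–Martin periodinane, NaHCO3, CH2Cl2, 0 °C
Reagents that add atoms: none
Why: Dess–Martin oxidation of a propargylic alcohol to the terminal ynone, used without delay.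

Step 7
Reactants: 9 methyl (1R,2S)-3-methylidene-2-(3-oxopent-4-yn-1-yl)cyclohexane-1-carboxylate
Product: 10 methyl (1R,2S)-2-[(4E)-5-(benzenesulfonyl)-3-oxopent-4-en-1-yl]-3-methylidenecyclohexane-1-carboxylate
Conditions: PhSO2Na, AcOH, THF/H2O, rt
Reagents that add atoms: sodium benzenesulfinate, [Na+].[O-]S(=O)c1ccccc1
Why: Conjugate addition of sulfinic acid to a terminal ynone (hydrosulfonylation); reversible sulfinate addition–elimination at the β-carbon lets the product settle as the E isomer, and the geometry is in any case lost in step 8.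

Step 8
Reactants: 10 methyl (1R,2S)-2-[(4E)-5-(benzenesulfonyl)-3-oxopent-4-en-1-yl]-3-methylidenecyclohexane-1-carboxylate
Product: 11 methyl (1R,4aS,5R,8aS)-5-[(benzenesulfonyl)methyl]-4a-methyl-6-oxodecahydronaphthalene-1-carboxylate
Conditions: Fe(acac)3 (0.5 equiv), PhSiH3 (2.5 equiv), EtOH/(CH2OH)2 5:1, 0.01 M, 60 °C
Reagents that add atoms: none
Why: Fe(acac)3 and PhSiH3 in ethanol form an iron hydride that transfers a hydrogen atom to the terminal carbon of the C10=C20 methylene, the only electron-rich alkene present, which creates the C20 methyl and a tertiary C10 radical. The radical adds 6-exo-trig to C9, the carbon β to the sulfone, and closes ring B; the α-sulfonyl radical at C11 is reduced by divalent iron and protonated by the solvent, so the closest known reaction type is the iron-hydride reductive olefin coupling run intramolecularly as a Giese cyclisation. C10 is controlled by C5: in the chair-like transition state the tether leaves C5 equatorially, held there by the trans equatorial C4 ester, and C9 bonds to C10 on the equatorial side, so the new methyl becomes axial and the fusion trans. C9 is set by the pseudo-equatorial sulfonylvinyl unit in the same chair, but the route does not rely on it because step 9 flattens C9. The step needs regioselection between C9 (6-exo) and C11 (7-endo, β to the ketone, followed by loss of a sulfonyl radical); ring size, the polar activation of C9 by the sulfone and the bulk of the sulfonyl group on C11 toward a tertiary radical should favour C9. Partial loss of sulfinate from 11 under the conditions would do no harm, since it only anticipates step 9.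

Step 9
Reactants: 11 methyl (1R,4aS,5R,8aS)-5-[(benzenesulfonyl)methyl]-4a-methyl-6-oxodecahydronaphthalene-1-carboxylate
Product: 12 methyl (1R,4aS,8aS)-4a-methyl-5-methylidene-6-oxodecahydronaphthalene-1-carboxylate
Conditions: DBU, CH2Cl2, 0 °C; cold aqueous citric acid wash; used at once
Reagents that add atoms: none
Why: E1cB elimination of benzenesulfinate from a β-sulfonyl ketone; both C9 epimers of 11 give the same enone, which is hindered by the quaternary C10 but is still used immediately to avoid dimerisation.

Step 10
Reactants: 13 (2R)-4-methoxy-2-methyl-4-oxobutanoic acid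
Product: 14 methyl (3R)-4-hydroxy-3-methylbutanoate
Conditions: BH3·SMe2, THF, 0 °C to rt; MeOH quench
Reagents that add atoms: none
Why: Chemoselective borane reduction of a carboxylic acid beside a methyl ester; the stereocentre is not involved.

Step 11
Reactants: 14 methyl (3R)-4-hydroxy-3-methylbutanoate
Product: 15 methyl (3R)-4-bromo-3-methylbutanoate
Conditions: CBr4, PPh3, CH2Cl2, 0 °C
Reagents that add atoms: carbon tetrabromide, BrC(Br)(Br)Br
Why: Appel bromination of a primary alcohol under neutral conditions, which avoids lactonisation of the hydroxy ester.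

Step 12
Reactants: 15 methyl (3R)-4-bromo-3-methylbutanoate
Product: 16 (3R)-4-bromo-3-methylbutan-1-ol
Conditions: i-Bu2AlH (2.2 equiv), CH2Cl2, −78 to 0 °C; aqueous potassium sodium tartrate
Reagents that add atoms: none
Why: Hydride reduction of the ester to the primary alcohol; a primary alkyl bromide is inert to i-Bu2AlH at this temperature.

Step 13
Reactants: 16 (3R)-4-bromo-3-methylbutan-1-ol
Product: 17 [(3R)-4-bromo-3-methylbutoxy](tert-butyl)dimethylsilane
Conditions: TBSCl, imidazole, CH2Cl2, rt
Reagents that add atoms: tert-butyldimethylsilyl chloride, CC(C)(C)[Si](C)(C)Cl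
Why: Silylation of a primary alcohol, done at once so that the bromo alcohol cannot cyclise to the tetrahydrofuran.

Step 14
Reactants: 12 methyl (1R,4aS,8aS)-4a-methyl-5-methylidene-6-oxodecahydronaphthalene-1-carboxylate; 17 [(3R)-4-bromo-3-methylbutoxy](tert-butyl)dimethylsilane
Product: 20 methyl (1R,4aS,5R,8aS)-5-[(3S)-5-{[tert-butyl(dimethyl)silyl]oxy}-3-methylpentyl]-4a-methyl-6-oxodecahydronaphthalene-1-carboxylate, via Grignard reagent 18 (not isolated), via silyl enol ether 19 (not isolated)
Conditions: 17, Mg, THF, rt; CuBr·SMe2 (10 mol %), Me3SiCl, THF, −78 °C, then 12; then K2CO3, MeOH, rt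
Reagents that add atoms: none
Why: Copper-catalysed conjugate addition of a Grignard reagent to an exocyclic enone, accelerated by Me3SiCl, forms C11–C12 and brings C13 unchanged from 17; methanolysis of the silyl enol ether under carbonate protonates C9 reversibly, from the α face opposite the axial C20 methyl, so the chain ends equatorial.

Step 15
Reactants: 20 methyl (1R,4aS,5R,8aS)-5-[(3S)-5-{[tert-butyl(dimethyl)silyl]oxy}-3-methylpentyl]-4a-methyl-6-oxodecahydronaphthalene-1-carboxylate
Product: 21 methyl (1R,4aS,5S,8aS)-5-[(3S)-5-{[tert-butyl(dimethyl)silyl]oxy}-3-methylpentyl]-4a-methyl-6-methylidenedecahydronaphthalene-1-carboxylate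
Conditions: Ph3PCH3Br (excess), KOt-Bu, toluene/THF, 70 °C
Reagents that add atoms: methyltriphenylphosphonium bromide, C[P+](c1ccccc1)(c1ccccc1)c1ccccc1.[Br-]
Why: Wittig methylenation of the hindered C8 ketone with excess ylide at raised temperature, as is usual for 8-oxolabdanes; C9 can only epimerise toward the equatorial, wanted epimer.

Step 16
Reactants: 21 methyl (1R,4aS,5S,8aS)-5-[(3S)-5-{[tert-butyl(dimethyl)silyl]oxy}-3-methylpentyl]-4a-methyl-6-methylidenedecahydronaphthalene-1-carboxylate
Product: 23 methyl (1S,4aR,5S,8aR)-5-[(3S)-5-{[tert-butyl(dimethyl)silyl]oxy}-3-methylpentyl]-1,4a-dimethyl-6-methylidenedecahydronaphthalene-1-carboxylate, via lithium ester enolate 22 (not isolated)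
Conditions: LiN(i-Pr)2, THF, −78 to 0 °C; MeI, DMPU, −78 °C to rt
Reagents that add atoms: iodomethane, CI
Why: Ester enolate alkylation; the exocyclic enolate is methylated from the α face because the β face is blocked 1,3-diaxially by the C20 methyl, which places C18 equatorial and the ester axial as C19.

Step 17
Reactants: 23 methyl (1S,4aR,5S,8aR)-5-[(3S)-5-{[tert-butyl(dimethyl)silyl]oxy}-3-methylpentyl]-1,4a-dimethyl-6-methylidenedecahydronaphthalene-1-carboxylate
Product: 24 (1S,4aR,5S,8aR)-5-[(3S)-5-{[tert-butyl(dimethyl)silyl]oxy}-3-methylpentyl]-1,4a-dimethyl-6-methylidenedecahydronaphthalene-1-carboxylic acid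
Conditions: n-PrSLi (from n-PrSH and n-BuLi), HMPA, rt; dilute HCl
Reagents that add atoms: none
Why: SN2 O-alkyl cleavage of a methyl ester by thiolate in a dipolar solvent, the standard answer to axial neopentyl esters that resist saponification; the silyl ether and the alkene are inert.

Step 18
Reactants: 24 (1S,4aR,5S,8aR)-5-[(3S)-5-{[tert-butyl(dimethyl)silyl]oxy}-3-methylpentyl]-1,4a-dimethyl-6-methylidenedecahydronaphthalene-1-carboxylic acid
Product: 25 (1S,4aR,5S,8aR)-5-[(3S)-5-hydroxy-3-methylpentyl]-1,4a-dimethyl-6-methylidenedecahydronaphthalene-1-carboxylic acid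
Conditions: Bu4NF (3 equiv), THF, rt; aq NH4Cl
Reagents that add atoms: none
Why: Fluoride cleavage of a primary silyl ether; no acid is used, so the exocyclic alkene stays in place.

Step 19
Reactants: 25 (1S,4aR,5S,8aR)-5-[(3S)-5-hydroxy-3-methylpentyl]-1,4a-dimethyl-6-methylidenedecahydronaphthalene-1-carboxylic acid; 26 octadecanoyl chloride
Product: 27 (1S,4aR,5S,8aR)-1,4a-dimethyl-6-methylidene-5-[(3S)-3-methyl-5-(octadecanoyloxy)pentyl]decahydronaphthalene-1-carboxylic acid
Conditions: pyridine, DMAP (cat.), CH2Cl2, 0 °C to rt; then aq NaHCO3/THF, acidify to pH 3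
Reagents that add atoms: none
Why: DMAP-catalysed O-acylation of the primary alcohol by the acid chloride; the neopentyl C19 acid is not esterified, and any mixed anhydride is hydrolysed at its unhindered stearoyl carbonyl in the bicarbonate work-up.

## Compound list

1 | methyl 3-oxocyclohex-1-ene-1-carboxylate | COC(=O)C1=CC(=O)CCC1 | starting material
2 | diphenylbis{[(3R)-3-(methoxycarbonyl)cyclohex-1-en-1-yl]oxy}silane | COC(=O)[C@@H]1CCCC(O[Si](c2ccccc2)(c2ccccc2)OC2=C[C@H](C(=O)OC)CCC2)=C1 | intermediate
3 | methyl (1R,2S)-3-oxo-2-(prop-2-en-1-yl)cyclohexane-1-carboxylate | O=C1CCC[C@@H](C(=O)OC)[C@@H]1CC=C | intermediate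
4 | methyl (1R,2S)-3-methylidene-2-(prop-2-en-1-yl)cyclohexane-1-carboxylate | C=C1CCC[C@@H](C(=O)OC)[C@@H]1CC=C | intermediate
5 | methyl (1R,2S)-2-{3-[bis(3-methylbutan-2-yl)boranyl]propyl}-3-methylidenecyclohexane-1-carboxylate (siamyl centres undefined) | C=C1CCC[C@@H](C(=O)OC)[C@@H]1CCCB(C(C)C(C)C)C(C)C(C)C | intermediate
6 | methyl (1R,2S)-2-(3-hydroxypropyl)-3-methylidenecyclohexane-1-carboxylate | C=C1CCC[C@@H](C(=O)OC)[C@@H]1CCCO | intermediate
7 | methyl (1R,2S)-3-methylidene-2-(3-oxopropyl)cyclohexane-1-carboxylate | C=C1CCC[C@@H](C(=O)OC)[C@@H]1CCC=O | intermediate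
8 | methyl (1R,2S)-2-(3-hydroxypent-4-yn-1-yl)-3-methylidenecyclohexane-1-carboxylate (both carbinol epimers) | C=C1CCC[C@@H](C(=O)OC)[C@@H]1CCC(O)C#C | intermediate
9 | methyl (1R,2S)-3-methylidene-2-(3-oxopent-4-yn-1-yl)cyclohexane-1-carboxylate | C=C1CCC[C@@H](C(=O)OC)[C@@H]1CCC(=O)C#C | intermediate
10 | methyl (1R,2S)-2-[(4E)-5-(benzenesulfonyl)-3-oxopent-4-en-1-yl]-3-methylidenecyclohexane-1-carboxylate | C=C1CCC[C@@H](C(=O)OC)[C@@H]1CCC(=O)/C=C/S(=O)(=O)c1ccccc1 | intermediate
11 | methyl (1R,4aS,5R,8aS)-5-[(benzenesulfonyl)methyl]-4a-methyl-6-oxodecahydronaphthalene-1-carboxylate | O=C1CC[C@@H]2[C@](C)(CCC[C@H]2C(=O)OC)[C@H]1CS(=O)(=O)c1ccccc1 | intermediate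
12 | methyl (1R,4aS,8aS)-4a-methyl-5-methylidene-6-oxodecahydronaphthalene-1-carboxylate | O=C1CC[C@@H]2[C@](C)(CCC[C@H]2C(=O)OC)C1=C | intermediate
13 | (2R)-4-methoxy-2-methyl-4-oxobutanoic acid | OC(=O)[C@H](C)CC(=O)OC | starting material
14 | methyl (3R)-4-hydroxy-3-methylbutanoate | OC[C@H](C)CC(=O)OC | intermediate
15 | methyl (3R)-4-bromo-3-methylbutanoate | BrC[C@H](C)CC(=O)OC | intermediate
16 | (3R)-4-bromo-3-methylbutan-1-ol | BrC[C@H](C)CCO | intermediate
17 | [(3R)-4-bromo-3-methylbutoxy](tert-butyl)dimethylsilane | BrC[C@H](C)CCO[Si](C)(C)C(C)(C)C | intermediate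
18 | {(2R)-4-[(tert-butyldimethylsilyl)oxy]-2-methylbutyl}magnesium bromide | Br[Mg]C[C@H](C)CCO[Si](C)(C)C(C)(C)C | intermediate
19 | methyl (1R,4aS,8aS)-5-[(3S)-5-{[tert-butyl(dimethyl)silyl]oxy}-3-methylpentyl]-4a-methyl-6-[(trimethylsilyl)oxy]-1,2,3,4,4a,7,8,8a-octahydronaphthalene-1-carboxylate | C[Si](C)(C)OC1=C(CC[C@H](C)CCO[Si](C)(C)C(C)(C)C)[C@@]2(C)CCC[C@@H](C(=O)OC)[C@@H]2CC1 | intermediate
20 | methyl (1R,4aS,5R,8aS)-5-[(3S)-5-{[tert-butyl(dimethyl)silyl]oxy}-3-methylpentyl]-4a-methyl-6-oxodecahydronaphthalene-1-carboxylate | O=C1CC[C@@H]2[C@](C)(CCC[C@H]2C(=O)OC)[C@H]1CC[C@H](C)CCO[Si](C)(C)C(C)(C)C | intermediate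
21 | methyl (1R,4aS,5S,8aS)-5-[(3S)-5-{[tert-butyl(dimethyl)silyl]oxy}-3-methylpentyl]-4a-methyl-6-methylidenedecahydronaphthalene-1-carboxylate | C=C1CC[C@@H]2[C@](C)(CCC[C@H]2C(=O)OC)[C@H]1CC[C@H](C)CCO[Si](C)(C)C(C)(C)C | intermediate
22 | lithium ester enolate of 21 (enolate geometry undefined) | C=C1CC[C@@H]2[C@](C)(CCCC2=C(OC)O[Li])[C@H]1CC[C@H](C)CCO[Si](C)(C)C(C)(C)C | intermediate
23 | methyl (1S,4aR,5S,8aR)-5-[(3S)-5-{[tert-butyl(dimethyl)silyl]oxy}-3-methylpentyl]-1,4a-dimethyl-6-methylidenedecahydronaphthalene-1-carboxylate | C=C1CC[C@@H]2[C@](C)(CCC[C@]2(C)C(=O)OC)[C@H]1CC[C@H](C)CCO[Si](C)(C)C(C)(C)C | intermediate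
24 | (1S,4aR,5S,8aR)-5-[(3S)-5-{[tert-butyl(dimethyl)silyl]oxy}-3-methylpentyl]-1,4a-dimethyl-6-methylidenedecahydronaphthalene-1-carboxylic acid | C=C1CC[C@@H]2[C@](C)(CCC[C@]2(C)C(=O)O)[C@H]1CC[C@H](C)CCO[Si](C)(C)C(C)(C)C | intermediate
25 | (1S,4aR,5S,8aR)-5-[(3S)-5-hydroxy-3-methylpentyl]-1,4a-dimethyl-6-methylidenedecahydronaphthalene-1-carboxylic acid | C=C1CC[C@@H]2[C@](C)(CCC[C@]2(C)C(=O)O)[C@H]1CC[C@H](C)CCO | intermediate
26 | octadecanoyl chloride | CCCCCCCCCCCCCCCCCC(=O)Cl | starting material
27 | (1S,4aR,5S,8aR)-1,4a-dimethyl-6-methylidene-5-[(3S)-3-methyl-5-(octadecanoyloxy)pentyl]decahydronaphthalene-1-carboxylic acid | C=C1CC[C@@H]2[C@](C)(CCC[C@]2(C)C(=O)O)[C@H]1CC[C@H](C)CCOC(=O)CCCCCCCCCCCCCCCCC | target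

## Step count and risk

Total: 19 steps. Longest linear sequence: 15 steps (steps 1–9 and 14–19); steps 10–13 are the side branch to bromide 17.

**Step 8 (key step).**
- Risk: the C10 radical may bond to C11 instead of C9. That carbon is β to the ketone, and 7-endo closure there would be followed by expulsion of a sulfonyl radical. Closure through a transition state with the forming bond axial on ring A would give the cis-fused decalin.
- Fallback: from 10, Luche reduction (NaBH4, CeCl3·7H2O, MeOH, −78 °C) should give methyl (1R,2S)-2-[(4E)-5-(benzenesulfonyl)-3-hydroxypent-4-en-1-yl]-3-methylidenecyclohexane-1-carboxylate F1. With the ketone gone the sulfone is the only activating group, so the same Fe(acac)3/PhSiH3 cyclisation is polarity-matched only at C9. It should give methyl (1R,4aS,5R,8aS)-5-[(benzenesulfonyl)methyl]-6-hydroxy-4a-methyldecahydronaphthalene-1-carboxylate F2, and Dess–Martin oxidation returns the route to 11.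

**Step 1.**
- Risk: poor facial selectivity of hydride delivery, or hydride transfer to the wrong alkene carbon, because an ester as the β-substituent lies outside the usual alkyl and aryl cases.
- Fallback: from 1, RhCl(PPh3)3-catalysed 1,4-hydrosilylation with Et3SiH gives racemic methyl 3-[(triethylsilyl)oxy]cyclohex-2-ene-1-carboxylate F3. Fluoride-mediated allylation (Bu4N[Ph3SiF2], allyl bromide) gives the racemic trans keto ester methyl (1RS,2SR)-3-oxo-2-(prop-2-en-1-yl)cyclohexane-1-carboxylate F4. Preparative supercritical-fluid chromatography on a chiral stationary phase separates the enantiomers and returns the route to 3.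

**Step 3.**
- Risk: competing hydroboration of the C10 methylene, since both alkenes are terminal.
- Fallback: from 4, cross-metathesis with pinacol vinylboronate (second-generation Hoveyda–Grubbs catalyst, CH2Cl2, 40 °C) gives methyl (1R,2S)-3-methylidene-2-[(2E)-3-(4,4,5,5-tetramethyl-1,3,2-dioxaborolan-2-yl)prop-2-en-1-yl]cyclohexane-1-carboxylate F5. Ring closure onto the methylene is impossible here because it would form a four-membered ring. Perborate oxidation of F5 gives aldehyde 7 directly.

**Step 14 (together with step 9).**
- Risk: dimerisation or polymerisation of the exo-methylene ketone before it meets the organocopper reagent, or 1,2-addition to the ketone.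
- Fallback: the sulfone is kept as a carbanion anchor. From 11, methylenation with Zn, CH2Br2 and TiCl4 (non-basic) gives methyl (1R,4aS,5S,8aS)-5-[(benzenesulfonyl)methyl]-4a-methyl-6-methylidenedecahydronaphthalene-1-carboxylate F6. LiOH then gives (1R,4aS,5S,8aS)-5-[(benzenesulfonyl)methyl]-4a-methyl-6-methylidenedecahydronaphthalene-1-carboxylic acid F7, whose carboxylate no longer competes for base. Bromide 17 is converted with NaI in acetone into tert-butyl{[(3R)-4-iodo-3-methylbutyl]oxy}dimethylsilane F8. The dianion of F7 (n-BuLi, 2.2 equiv, THF/HMPA, −78 °C) is alkylated with F8 to give (1R,4aS,5S,8aS)-5-[(3R)-1-(benzenesulfonyl)-5-{[tert-butyl(dimethyl)silyl]oxy}-3-methylpentyl]-4a-methyl-6-methylidenedecahydronaphthalene-1-carboxylic acid F9. Sodium amalgam Na(Hg) with Na2HPO4 in MeOH removes the sulfone to give (1R,4aS,5S,8aS)-5-[(3S)-5-{[tert-butyl(dimethyl)silyl]oxy}-3-methylpentyl]-4a-methyl-6-methylidenedecahydronaphthalene-1-carboxylic acid F10. Esterification with Me3SiCHN2 in MeOH returns the route to 21.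

**Step 16.**
- Risk: incomplete enolisation, because the C4 hydrogen is axial and lies under the C20 methyl, or erosion of facial selectivity.
- Fallback: from 21, i-Bu2AlH at −78 °C gives (1R,4aS,5S,8aS)-5-[(3S)-5-{[tert-butyl(dimethyl)silyl]oxy}-3-methylpentyl]-4a-methyl-6-methylidenedecahydronaphthalene-1-carbaldehyde F11. Its far more acidic α-hydrogen is removed by KOt-Bu and the enolate is C-methylated with MeI from the same α face, giving (1S,4aR,5S,8aR)-5-[(3S)-5-{[tert-butyl(dimethyl)silyl]oxy}-3-methylpentyl]-1,4a-dimethyl-6-methylidenedecahydronaphthalene-1-carbaldehyde F12. Pinnick oxidation (NaClO2, NaH2PO4, 2-methylbut-2-ene) returns the route to acid 24 and bypasses the ester cleavage of step 17.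

## Further compounds

F1 | step 8 | methyl (1R,2S)-2-[(4E)-5-(benzenesulfonyl)-3-hydroxypent-4-en-1-yl]-3-methylidenecyclohexane-1-carboxylate (both carbinol epimers) | C=C1CCC[C@@H](C(=O)OC)[C@@H]1CCC(O)/C=C/S(=O)(=O)c1ccccc1
F2 | step 8 | methyl (1R,4aS,5R,8aS)-5-[(benzenesulfonyl)methyl]-6-hydroxy-4a-methyldecahydronaphthalene-1-carboxylate (both carbinol epimers) | OC1CC[C@@H]2[C@](C)(CCC[C@H]2C(=O)OC)[C@H]1CS(=O)(=O)c1ccccc1
F3 | step 1 | methyl 3-[(triethylsilyl)oxy]cyclohex-2-ene-1-carboxylate (racemic) | CC[Si](CC)(CC)OC1=CC(C(=O)OC)CCC1
F4 | step 1 | methyl (1RS,2SR)-3-oxo-2-(prop-2-en-1-yl)cyclohexane-1-carboxylate (racemate, both enantiomers written) | O=C1CCC[C@@H](C(=O)OC)[C@@H]1CC=C.O=C1CCC[C@H](C(=O)OC)[C@H]1CC=C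
F5 | step 3 | methyl (1R,2S)-3-methylidene-2-[(2E)-3-(4,4,5,5-tetramethyl-1,3,2-dioxaborolan-2-yl)prop-2-en-1-yl]cyclohexane-1-carboxylate | C=C1CCC[C@@H](C(=O)OC)[C@@H]1C/C=C/B1OC(C)(C)C(C)(C)O1
F6 | step 14 | methyl (1R,4aS,5S,8aS)-5-[(benzenesulfonyl)methyl]-4a-methyl-6-methylidenedecahydronaphthalene-1-carboxylate | C=C1CC[C@@H]2[C@](C)(CCC[C@H]2C(=O)OC)[C@H]1CS(=O)(=O)c1ccccc1
F7 | step 14 | (1R,4aS,5S,8aS)-5-[(benzenesulfonyl)methyl]-4a-methyl-6-methylidenedecahydronaphthalene-1-carboxylic acid | C=C1CC[C@@H]2[C@](C)(CCC[C@H]2C(=O)O)[C@H]1CS(=O)(=O)c1ccccc1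
F8 | step 14 | tert-butyl{[(3R)-4-iodo-3-methylbutyl]oxy}dimethylsilane | IC[C@H](C)CCO[Si](C)(C)C(C)(C)C
F9 | step 14 | (1R,4aS,5S,8aS)-5-[(3R)-1-(benzenesulfonyl)-5-{[tert-butyl(dimethyl)silyl]oxy}-3-methylpentyl]-4a-methyl-6-methylidenedecahydronaphthalene-1-carboxylic acid (both C11 epimers) | C=C1CC[C@@H]2[C@](C)(CCC[C@H]2C(=O)O)[C@H]1C(C[C@H](C)CCO[Si](C)(C)C(C)(C)C)S(=O)(=O)c1ccccc1
F10 | step 14 | (1R,4aS,5S,8aS)-5-[(3S)-5-{[tert-butyl(dimethyl)silyl]oxy}-3-methylpentyl]-4a-methyl-6-methylidenedecahydronaphthalene-1-carboxylic acid | C=C1CC[C@@H]2[C@](C)(CCC[C@H]2C(=O)O)[C@H]1CC[C@H](C)CCO[Si](C)(C)C(C)(C)C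
F11 | step 16 | (1R,4aS,5S,8aS)-5-[(3S)-5-{[tert-butyl(dimethyl)silyl]oxy}-3-methylpentyl]-4a-methyl-6-methylidenedecahydronaphthalene-1-carbaldehyde | C=C1CC[C@@H]2[C@](C)(CCC[C@H]2C=O)[C@H]1CC[C@H](C)CCO[Si](C)(C)C(C)(C)C
F12 | step 16 | (1S,4aR,5S,8aR)-5-[(3S)-5-{[tert-butyl(dimethyl)silyl]oxy}-3-methylpentyl]-1,4a-dimethyl-6-methylidenedecahydronaphthalene-1-carbaldehyde | C=C1CC[C@@H]2[C@](C)(CCC[C@]2(C)C=O)[C@H]1CC[C@H](C)CCO[Si](C)(C)C(C)(C)C
A1 | alternative 1 | methyl 6-{[tert-butyl(dimethyl)silyl]oxy}-5-formyl-1,4a-dimethyl-1,2,3,4,4a,5,6,8a-octahydronaphthalene-1-carboxylate (trans-fused Diels–Alder adduct, configuration as in the SMILES) | CC(C)(C)[Si](C)(C)O[C@H]1C=C[C@@H]2[C@](C)(CCC[C@]2(C)C(=O)OC)[C@H]1C=O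
A2 | alternative 1 | methyl (6E)-2-[(1E,3E)-4-{[tert-butyl(dimethyl)silyl]oxy}buta-1,3-dien-1-yl]-2,6-dimethyl-8-oxooct-6-enoate (C2 configuration as in the SMILES) | O=C/C=C(\C)CCC[C@](C)(C(=O)OC)/C=C/C=C/O[Si](C)(C)C(C)(C)C
A3 | alternative 2 | methyl 1-methyl-3-oxo-2-(prop-2-en-1-yl)cyclohexane-1-carboxylate (allyl trans to ester) | COC(=O)[C@@]1(C)CCCC(=O)[C@@H]1CC=C
A4 | alternative 3 | trans-fused 5',8a'-dimethyloctahydro-2'H-spiro[[1,3]dioxolane-2,1'-naphthalene]-5'-carbaldehyde (axial aldehyde) | O=C[C@@]1(C)CCC[C@@]2(C)[C@H]1CCCC23OCCO3
A5 | alternative 3 | C4–C19 epoxide of the trans-fused bicyclo[5.4.0]undecane homologue carrying the C18 and C20 methyls and the C9 ethylene ketal | C[C@]12O[C@H]1CCC[C@@]3(C)[C@H]2CCCC34OCCO4
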